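**Strategy.** The route rests on disconnecting the C2–O and C5–O bonds of the cyclohexenone ring. The C2 carbonyl and the C5 oxygen stand 1,4 to each other across the C1=C6 double bond, the pattern left by a cyclohexa-1,3-diene endoperoxide after base-induced isomerisation. One photooxygenation delivers both oxygens, moves the alkene to C1=C6 and fixes the C5 oxygen relative to the C4 isopropyl group. Its substrate is a cryptone-derived (R)-5-isopropylcyclohexa-1,3-diene carrying a silyl-protected hydroxymethyl group on C1. Afterwards C5 is inverted by Mitsunobu angeloylation before C3 is oxygenated, so that both neighbouring groups steer the enol ether oxidation trans to isopropyl. The epoxyangelate comes from angelic acid by asymmetric epoxidation.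

Key step: step 6

Remark: ring atoms carry the target numbering throughout (C1 bears C7, C2 is the carbonyl carbon, C3 and C5 carry the ester oxygens, C4 the isopropyl group, C6 is the vinylic CH); cis and trans refer to the C4 isopropyl group.

Step 1
Reactants: 1 isovaleraldehyde; 2 methyl vinyl ketone
Product: 4 (R)-cryptone [(R)-4-isopropylcyclohex-2-en-1-one], via keto aldehyde 3 (not isolated)
Conditions: (R)-2-[methoxy(diphenyl)methyl]pyrrolidine (5 mol%), ethyl 3,4-dihydroxybenzoate (20 mol%), neat, 4 °C; then LiOH (0.5 equiv), iPrOH, rt
Reagents that add atoms: none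
Why: Enamine-catalysed Michael addition in which the E-enamine of 1 is attacked by 2 on the face remote from the diarylmethyl group of the (R)-pyrrolidine, which sets the (R) centre of 3, followed by intramolecular aldol condensation of the methyl ketone onto the aldehyde (Robinson-type annulation) that closes the enone without involving that centre.

Step 2
Reactants: 4 (R)-cryptone
Product: 6 (R)-4-isopropylcyclohexa-1,5-dien-1-yl trifluoromethanesulfonate, via lithium dienolate 5 (not isolated)
Conditions: LiN(iPr)2, THF, −78 °C; then PhNTf2, −78 °C → 0 °C; aq. NH4Cl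
Reagents that add atoms: N-phenylbis(trifluoromethanesulfonimide), O=S(=O)(N(c1ccccc1)S(=O)(=O)C(F)(F)F)C(F)(F)F
Why: Kinetic deprotonation at the α′-methylene gives the cross-conjugated lithium dienolate without touching the γ-stereocentre, and O-sulfonylation (enol triflate formation) fixes the 1,3-diene.

Step 3
Reactants: 6 dienyl triflate
Product: 7 methyl (R)-4-isopropylcyclohexa-1,5-diene-1-carboxylate
Conditions: Pd(OAc)2 (5 mol%), PPh3 (10 mol%), CO (1 atm), MeOH, Et3N, DMF, rt
Reagents that add atoms: carbon monoxide, [C-]#[O+]; methanol, CO
Why: Palladium-catalysed alkoxycarbonylation of an alkenyl triflate, in which oxidative addition to zerovalent palladium formed in situ, CO insertion and methanolysis of the acylpalladium species install C7 at room temperature, well below the range of sigmatropic hydrogen shifts in the diene.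

Step 4
Reactants: 7 dienyl ester
Product: 8 [(R)-4-isopropylcyclohexa-1,5-dien-1-yl]methanol
Conditions: iBu2AlH (2.5 equiv), CH2Cl2, −78 °C → 0 °C; aq. KNaC4H4O6
Reagents that add atoms: none
Why: 1,2-Reduction of the conjugated ester by the aluminium hydride (ester to primary alcohol through the aldehyde) leaves the diene and the C4 centre as spectators.

Step 5
Reactants: 8 dienyl alcohol
Product: 9 (R)-5-isopropyl-2-[(tert-butyldimethylsilyloxy)methyl]cyclohexa-1,3-diene
Conditions: tBuMe2SiCl, imidazole, CH2Cl2, 0 °C → rt
Reagents that add atoms: tert-butyldimethylsilyl chloride, CC(C)(C)[Si](C)(C)Cl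
Why: Imidazole-promoted silyl ether formation on the primary alcohol gives a group that should withstand singlet oxygen, amine base, Mitsunobu, enolate and acylation conditions and leaves with fluoride at the end.

Step 6
Reactants: 9 silyloxymethyl diene
Product: 10 (1R,4S,7R)-5-[(tert-butyldimethylsilyloxy)methyl]-7-isopropyl-2,3-dioxabicyclo[2.2.2]oct-5-ene (peroxide bridge from C2 to C5, anti to isopropyl)
Conditions: O2, 5,10,15,20-tetraphenylporphyrin (0.5 mol%), white LED light, CH2Cl2, −78 °C
Reagents that add atoms: dioxygen, O=O
Why: Energy transfer from the photoexcited porphyrin turns triplet O2 into singlet oxygen, which adds suprafacially across C2 and C5 of the s-cis-locked diene in a concerted [4+2] cycloaddition, the reaction type known from dye-sensitised photooxygenation of α-phellandrene and other cyclohexa-1,3-dienes. The one new ring, the six-membered 1,2-dioxane of the 2,3-dioxabicyclo[2.2.2]octene, closes by forming both C–O bonds in this single cycloaddition while the double bond moves to C1=C6. The C2 and C5 stereocentres arise together from the choice of diene face, and that choice is governed by the C4 stereocentre, whose isopropyl group sits next to the C5 terminus and shields its own face, so the bridge should form anti to it. The step needs π-facial selectivity and cycloaddition over ene reaction; the first rests on the C4 isopropyl group and is sharpened by the low temperature, the second on the cisoid ring diene, which takes up singlet oxygen faster by [4+2] addition than by allylic hydrogen abstraction. The silyl ether is inert to singlet oxygen, and any syn isomer is removed by chromatography.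

Step 7
Reactants: 10 endoperoxide
Product: 11 (4R,5R)-4-hydroxy-5-isopropyl-2-[(tert-butyldimethylsilyloxy)methyl]cyclohex-2-en-1-one (C2 ketone, C5 hydroxyl trans to isopropyl)
Conditions: Et3N (1.5 equiv), CH2Cl2, 0 °C → rt
Reagents that add atoms: none
Why: Kornblum–DeLaMare rearrangement in which the amine removes the bridgehead hydrogen on C2, flanked only by the C3 methylene and the in-plane CH2OSi group whereas the C5 hydrogen lies gauche to the C4 isopropyl group, and the O–O bond breaks in the same event to give the C2 ketone and the C5 alcohol with the C5 configuration unchanged.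

Step 8
Reactants: 11 trans-hydroxy enone; 12 angelic acid
Product: 13 (1S,6R)-6-isopropyl-4-oxo-3-[(tert-butyldimethylsilyloxy)methyl]cyclohex-2-en-1-yl (Z)-2-methylbut-2-enoate (C5 angelate cis to isopropyl)
Conditions: PPh3, diisopropyl azodicarboxylate, toluene, 0 °C → rt
Reagents that add atoms: none
Why: Mitsunobu esterification in which the allylic C5 hydroxyl is activated as its oxyphosphonium ion and displaced by angelate in an SN2 step with inversion, which places the ester cis to isopropyl, while anti elimination is unavailable because the C4 hydrogen is cis to the leaving group and the neutral conditions preserve the Z geometry of the acid.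

Step 9
Reactants: 13 C5 angelate
Product: 16 α-hydroxy ketone (C3 hydroxyl trans to isopropyl; C5 angelate cis), via silyl dienol ether 14 (not isolated), via silyloxy epoxide 15 (not isolated)
Conditions: LiN(SiMe3)2, Me3SiCl, THF, −78 °C; then dimethyldioxirane, acetone/CH2Cl2, −78 °C → −30 °C; then aq. citric acid, THF, 0 °C
Reagents that add atoms: dimethyldioxirane, CC1(C)OO1
Why: Rubottom oxidation in which kinetic deprotonation at C3, the only enolisable α-position, and O-silylation give the 2-silyloxy diene, whose electron-rich C2=C3 bond is epoxidised from the face opposite both the C4 isopropyl and the C5 angelate groups, so that acid opening of the silyloxy epoxide leaves the C3 hydroxyl trans to isopropyl.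

Step 10
Reactants: 12 angelic acid
Product: 17 (Z)-2-methylbut-2-en-1-ol
Conditions: LiAlH4, Et2O, 0 °C → reflux; aq. NaOH work-up
Reagents that add atoms: none
Why: Hydride reduction of the carboxylic acid to the primary allylic alcohol, in which the trisubstituted alkene is not reduced and its Z geometry is kept.

Step 11
Reactants: 17 (Z)-2-methylbut-2-en-1-ol
Product: 18 [(2S,3R)-2,3-dimethyloxiran-2-yl]methanol
Conditions: Ti(OiPr)4 (10 mol%), L-(+)-diethyl tartrate (12 mol%), tBuOOH, 4 Å molecular sieves, CH2Cl2, −20 °C
Reagents that add atoms: tert-butyl hydroperoxide, CC(C)(C)OO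
Why: Katsuki–Sharpless asymmetric epoxidation in which the titanium L-(+)-tartrate complex delivers oxygen to the alkene face that gives the (2S)-epoxy alcohol, as it does for other primary allylic alcohols, while the Z geometry is carried into the trans arrangement of the two methyl groups (3R).

Step 12
Reactants: 18 epoxy alcohol
Product: 19 (2R,3R)-2,3-dimethyloxirane-2-carboxylic acid
Conditions: TEMPO (20 mol%), PhI(OAc)2 (2.2 equiv), MeCN/H2O 1:1, rt
Reagents that add atoms: water, O
Why: Oxoammonium-mediated oxidation takes the primary alcohol through the aldehyde hydrate to the acid under near-neutral conditions that leave the epoxide and both stereocentres untouched (the descriptor at C2 changes only because the substituent priorities change).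

Step 13
Reactants: 16 α-hydroxy ketone; 19 epoxy acid
Product: 21 tert-butyldimethylsilyl ether of the target, via mixed anhydride 20 (not isolated)
Conditions: 19, 2,4,6-trichlorobenzoyl chloride, Et3N, THF, 0 °C → rt; then 16, DMAP, toluene, rt
Reagents that add atoms: none
Why: Yamaguchi esterification in which DMAP attacks the mixed anhydride at the less hindered epoxyacyl carbonyl and the acylpyridinium ion acylates the C3 hydroxyl, the only free hydroxyl in 16, with retention at C3 and at both epoxide carbons.

Step 14
Reactants: 21 silyl ether
Product: 22 target, (1S,5R,6R)-3-(hydroxymethyl)-5-{[(2Z)-2-methylbut-2-enoyl]oxy}-2-oxo-6-(propan-2-yl)cyclohex-3-en-1-yl (2R,3R)-2,3-dimethyloxirane-2-carboxylate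
Conditions: HF·pyridine, pyridine, THF, 0 °C → rt
Reagents that add atoms: none
Why: Fluoride-mediated cleavage of the primary silyl ether under pyridine-buffered conditions, which the two esters, the trisubstituted epoxide and the enone should survive, releases the C7 hydroxyl.

**Compound list**

1 | isovaleraldehyde (3-methylbutanal) | CC(C)CC=O | starting material
2 | methyl vinyl ketone (but-3-en-2-one) | C=CC(C)=O | starting material
3 | (R)-2-isopropyl-5-oxohexanal (keto aldehyde) | O=C[C@@H](C(C)C)CCC(C)=O | intermediate
4 | (R)-cryptone, (R)-4-isopropylcyclohex-2-en-1-one | O=C1C=C[C@@H](C(C)C)CC1 | intermediate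
5 | lithium (R)-4-isopropylcyclohexa-1,5-dien-1-olate (lithium dienolate) | C1=CC([O-])=CC[C@@H]1C(C)C.[Li+] | intermediate
6 | (R)-4-isopropylcyclohexa-1,5-dien-1-yl trifluoromethanesulfonate | C1=CC(OS(=O)(=O)C(F)(F)F)=CC[C@@H]1C(C)C | intermediate
7 | methyl (R)-4-isopropylcyclohexa-1,5-diene-1-carboxylate | C1=CC(C(=O)OC)=CC[C@@H]1C(C)C | intermediate
8 | [(R)-4-isopropylcyclohexa-1,5-dien-1-yl]methanol | C1=CC(CO)=CC[C@@H]1C(C)C | intermediate
9 | (R)-5-isopropyl-2-[(tert-butyldimethylsilyloxy)methyl]cyclohexa-1,3-diene | C1=CC(CO[Si](C)(C)C(C)(C)C)=CC[C@@H]1C(C)C | intermediate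
10 | (1R,4S,7R)-5-[(tert-butyldimethylsilyloxy)methyl]-7-isopropyl-2,3-dioxabicyclo[2.2.2]oct-5-ene (O–O bridge C2 to C5, anti to isopropyl) | [C@@H]12C=C(CO[Si](C)(C)C(C)(C)C)[C@@H](OO1)C[C@@H]2C(C)C | intermediate
11 | (4R,5R)-4-hydroxy-5-isopropyl-2-[(tert-butyldimethylsilyloxy)methyl]cyclohex-2-en-1-one (C5–OH trans to isopropyl) | O[C@H]1C=C(CO[Si](C)(C)C(C)(C)C)C(=O)C[C@@H]1C(C)C | intermediate
12 | angelic acid, (Z)-2-methylbut-2-enoic acid | C/C=C(/C)C(=O)O | starting material
13 | (1S,6R)-6-isopropyl-4-oxo-3-[(tert-butyldimethylsilyloxy)methyl]cyclohex-2-en-1-yl (Z)-2-methylbut-2-enoate (C5 angelate cis to isopropyl) | C/C=C(/C)C(=O)O[C@@H]1C=C(CO[Si](C)(C)C(C)(C)C)C(=O)C[C@@H]1C(C)C | intermediate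
14 | silyl dienol ether of 13 (C2 trimethylsilyloxy, C2=C3 and C1=C6 double bonds) | C/C=C(/C)C(=O)O[C@@H]1C=C(CO[Si](C)(C)C(C)(C)C)C(O[Si](C)(C)C)=C[C@@H]1C(C)C | intermediate
15 | silyloxy epoxide (C2–C3 epoxide, oxygen on the face opposite isopropyl and angelate; trimethylsilyloxy on C2) | C/C=C(/C)C(=O)O[C@@H]1C=C(CO[Si](C)(C)C(C)(C)C)[C@@]2(O[Si](C)(C)C)O[C@H]2[C@@H]1C(C)C | intermediate
16 | α-hydroxy ketone (C3–OH trans to isopropyl, C5 angelate cis, C7 silyl ether) | C/C=C(/C)C(=O)O[C@@H]1C=C(CO[Si](C)(C)C(C)(C)C)C(=O)[C@@H](O)[C@@H]1C(C)C | intermediate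
17 | (Z)-2-methylbut-2-en-1-ol | C/C=C(/C)CO | intermediate
18 | [(2S,3R)-2,3-dimethyloxiran-2-yl]methanol | OC[C@]1(C)O[C@@H]1C | intermediate
19 | (2R,3R)-2,3-dimethyloxirane-2-carboxylic acid | OC(=O)[C@]1(C)O[C@@H]1C | intermediate
20 | (2R,3R)-2,3-dimethyloxirane-2-carboxylic 2,4,6-trichlorobenzoic anhydride (mixed anhydride) | Clc1cc(Cl)c(C(=O)OC(=O)[C@]2(C)O[C@@H]2C)c(Cl)c1 | intermediate
21 | C7 tert-butyldimethylsilyl ether of the target (3S,4R,5R in target numbering) | C/C=C(/C)C(=O)O[C@@H]1C=C(CO[Si](C)(C)C(C)(C)C)C(=O)[C@@H](OC(=O)[C@]2(C)O[C@@H]2C)[C@@H]1C(C)C | intermediate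
22 | (1S,5R,6R)-3-(hydroxymethyl)-5-{[(2Z)-2-methylbut-2-enoyl]oxy}-2-oxo-6-(propan-2-yl)cyclohex-3-en-1-yl (2R,3R)-2,3-dimethyloxirane-2-carboxylate | C/C=C(/C)C(=O)O[C@@H]1C=C(CO)C(=O)[C@@H](OC(=O)[C@]2(C)O[C@@H]2C)[C@@H]1C(C)C | target

**Count.** Total steps: 14. Longest linear sequence: 11 (steps 1–9, 13, 14); steps 10–12 form the side branch that joins at step 13.

**Steps most likely to fail**

1. Step 6. Singlet oxygen is small, so it may attack both faces of the diene with only a modest preference for the face anti to isopropyl, and some ene reaction may compete. Fallback, setting out from 9 and returning at 13: the photooxygenation is run as before and the isomer with the bridge on the isopropyl face, syn-endoperoxide F1, is carried on instead of being discarded. Et3N in CH2Cl2 should rearrange it to the hydroxy enone with the C5 hydroxyl cis to isopropyl, cis-hydroxy enone F2, which already has the C5 configuration of the target. Acylation with retention (angelic acid, 2,4,6-trichlorobenzoyl chloride, Et3N, toluene) then gives 13, so both faces of attack lead to the same compound.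

2. Step 7. The base may abstract the bridgehead hydrogen at C5 instead of C2, since the steric difference between the two is not large, which would place the ketone at C5. Fallback, setting out from 10 and returning at 13, which avoids any choice between the two hydrogens:
   - thiourea in MeOH reduces the O–O bond to the cis-ene-diol F3;
   - Bu4NF in THF removes the silyl group to give triol F4;
   - 2,2-dimethoxypropane and pyridinium p-toluenesulfonate close the C2/C7 1,3-diol to the six-membered acetonide F5, leaving the C5 hydroxyl as the only free one;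
   - Mitsunobu reaction with angelic acid (PPh3, diisopropyl azodicarboxylate) gives the inverted angelate F6;
   - aqueous acetic acid releases the C2/C7 diol F7;
   - tBuMe2SiCl and imidazole at −20 °C silylate the primary hydroxyl to give silyl ether F8;
   - Dess–Martin periodinane oxidises the remaining C2 alcohol to 13.

3. Step 8. Displacement at the hindered C5 oxyphosphonium ion by the weakly acidic, branched angelic acid may be slow, so that acyl transfer with retention or isomerisation of the Z acid intervenes. Fallback, setting out from 11 and returning at 13: Mitsunobu reaction with the stronger and smaller chloroacetic acid gives the inverted chloroacetate F9. Thiourea and NaHCO3 in EtOH remove the chloroacetyl group selectively to give the cis-hydroxy enone F2 already described. Acylation with angelic acid under the mixed-anhydride conditions given above then returns to 13.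

**Further compounds**

F1 | step 6 | (1S,4R,7R)-5-[(tert-butyldimethylsilyloxy)methyl]-7-isopropyl-2,3-dioxabicyclo[2.2.2]oct-5-ene (syn-endoperoxide, bridge cis to isopropyl) | [C@H]12C=C(CO[Si](C)(C)C(C)(C)C)[C@H](OO1)C[C@@H]2C(C)C
F2 | step 6 | (4S,5R)-4-hydroxy-5-isopropyl-2-[(tert-butyldimethylsilyloxy)methyl]cyclohex-2-en-1-one (cis-hydroxy enone) | O[C@@H]1C=C(CO[Si](C)(C)C(C)(C)C)C(=O)C[C@@H]1C(C)C
F3 | step 7 | cis-ene-diol (C2 and C5 hydroxyls both trans to isopropyl, C7 silyl ether) | O[C@H]1C=C(CO[Si](C)(C)C(C)(C)C)[C@@H](O)C[C@@H]1C(C)C
F4 | step 7 | triol (C2, C5 and C7 hydroxyls free) | O[C@H]1C=C(CO)[C@@H](O)C[C@@H]1C(C)C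
F5 | step 7 | C2/C7 acetonide with free C5 hydroxyl trans to isopropyl | O[C@H]1C=C2COC(C)(C)O[C@H]2C[C@@H]1C(C)C
F6 | step 7 | C2/C7 acetonide C5 angelate (ester cis to isopropyl) | C/C=C(/C)C(=O)O[C@@H]1C=C2COC(C)(C)O[C@H]2C[C@@H]1C(C)C
F7 | step 7 | C5 angelate C2/C7 diol | C/C=C(/C)C(=O)O[C@@H]1C=C(CO)[C@@H](O)C[C@@H]1C(C)C
F8 | step 7 | C5 angelate C7 silyl ether with free C2 hydroxyl | C/C=C(/C)C(=O)O[C@@H]1C=C(CO[Si](C)(C)C(C)(C)C)[C@@H](O)C[C@@H]1C(C)C
F9 | step 8 | C5 chloroacetate cis to isopropyl (inverted) | ClCC(=O)O[C@@H]1C=C(CO[Si](C)(C)C(C)(C)C)C(=O)C[C@@H]1C(C)C
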